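In a one-step world substrate would turn into target and stay there, but in this flask substrate has two ways out and target has one.

    substrate + free catalyst ⇌ catalyst intermediate A (K1 = 58 L mol⁻¹, k1 = 1.51 × 10⁶ L mol⁻¹ h⁻¹)
    catalyst intermediate A ⇌ catalyst intermediate B (K2 = 1.22, k2 = 622 h⁻¹)
    reagent + catalyst intermediate B → catalyst intermediate C (k3 = 16100 L mol⁻¹ h⁻¹)
    catalyst intermediate C → free catalyst + target (k4 = 572 h⁻¹)
    target → over-reaction product (k5 = 0.116 h⁻¹)
    2 substrate → self-condensation product (k6 = 33.8 L mol⁻¹ h⁻¹)

| flask | substrate | reagent | free catalyst | time |
|---|---|---|---|---|
| Monday's | 0.020 M | 0.0360 M | 26 µM | 12 h |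
| Sunday's | 0.020 M | 0.0360 M | 26 µM | 25 h |

* which of these there is most of at the end, counted by the substrate in it, Monday's (over-reaction product / catalyst intermediate A / target / substrate)
* which of these there is most of at the end, counted by the substrate in it, Sunday's (over-reaction product / catalyst intermediate A / target / substrate)
* final amount of the leader among these, as a percentage of the substrate charged, in Monday's
* final amount of the leader among these, as a percentage of the substrate charged, in Sunday's

- a species is counted by the substrate in it: one self-condensation product counts as two
- a doubled species enters its step squared and goes two at a time
- run time (Monday's): 12 h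

Below, x is the fraction of the charged substrate still free.

*What does the catalyst do, as one rate?* Catalyst intermediate A falls back at 26000 h⁻¹, faster than it moves on at 622 h⁻¹, so I hold it in equilibrium with substrate and free catalyst. I hold reagent at its charge, which makes its attack on catalyst intermediate B pseudo-first-order at 580 h⁻¹, while B returns to A at 510 h⁻¹. Net, A goes forward at 331 h⁻¹. Dilute substrate therefore falls at κ = 0.499 h⁻¹.

*And at full charge?* Bound forms then outnumber free catalyst by L = 2.49, so the catalytic rate is κx divided by one plus Lx. That is 0.143 h⁻¹ at the start, slower than self-condensation at 1.35 h⁻¹.

*Then is the catalyst beaten?* Early, yes, but self-condensation goes with x squared. Dividing one rate by the other removes time. With r = 2.71, the catalytic part of each bit of substrate is w, the reciprocal of one plus rx(one plus Lx). The catalytic share f, the fraction of the charge that ever reaches target, is w integrated over x from zero to one. Simpson's rule, with w at one where x is zero, 0.247 midway and 0.0956 at the start, weighs the midpoint against the mean of the two ends and gives f = 34.7%.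

*And the clock?* Let the feed die as e^(−κt) and let target decay at λ = 0.116 h⁻¹. Integrating gives target = fS, with S = κ/(κ−λ) times (e^(−λt) − e^(−κt)), and over-reaction product is what remains of f after target and the unfed part fe^(−κt). S is 32.1% on Monday's and 7.17% on Sunday's.

I commit to over-reaction product on Monday's at 23.5%, and over-reaction product on Sunday's at 32.3%.

The forecast gives over-reaction product at 23% (20% to 26%) for Monday's and over-reaction product at 31% (28% to 34%) for Sunday's, holding that “Self-condensation, which is not among the listed options, takes most of the substrate early”.

The simulation gives over-reaction product at 22.1% on Monday's and over-reaction product at 30.9% on Sunday's, with target at 11.2% and 2.53%.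

In Sunday's flask the ceiling f is low mainly through self-condensation: with that step taken away, over-reaction product goes from 30.9% to 88.1%. Monday's flask left for 120 h stands at 33.4%.

Read at 3.0 h, Monday's recipe should by f hold target at 21.8% and over-reaction product at 5.13%, the order reversed. The computed flask holds 19.5% and 4.44%.

The constants were drawn at random within sensible limits; the run is a simulation.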